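**Plan**
1. The retrosynthesis first removes two benzyl groups, one dioxolane and the methyl on O-2 of ring B. It then cuts the depside bond between the ring A carbonyl carbon and O-4 of ring B.
2. Ring B is a resorcylate. C1 with its carboxyl carbon, oxygenated C2 and C3 form the carbon chain of an acetoacetate, while oxygenated C4, C5 and pentyl-bearing C6 are C1–C3 of a 3-oxooctanoyl unit, so the ring is cut at C3–C4 and C1–C6.
3. Ring A is bought as the arene of methyl orsellinate. Only the benzylic CH2–C(=O) bond of its 2-oxoheptyl chain is cut, back to a toluate anion and a hexanoyl Weinreb amide.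
4. Forward, ring B is the only ring built, by a formal (3+3) cycloaromatization, while ring A is elaborated in parallel. The halves are joined at the free 4-hydroxyl, the chelated 2-hydroxyl is methylated, the ketone is unmasked, and hydrogenolysis ends the route.
5. The target has no stereocentre. All control is regiochemical and rests on the order of bond formation in the ring synthesis and on the difference between free and hydrogen-bonded hydroxyls.

Key step: step 6

Assumption: the double-bond geometries drawn for the silyl enol ethers are those expected for the major isomers. They have no consequence, because these carbons end up as arene carbons.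

**Step 1**
Reactants: 1 benzyl acetoacetate
Product: 2 benzyl (E)-3-(trimethylsilyloxy)but-2-enoate
Conditions: Me3SiCl (1.2 equiv), Et3N (1.3 equiv), hexane, rt; filter under Ar, concentrate
Reagents that add atoms: chlorotrimethylsilane, C[Si](C)(C)Cl
Why: O-silylation of the enol of a beta-keto ester under soft enolization with amine base is the routine first stage in making 1,3-bis(silyloxy)dienes.

**Step 2**
Reactants: 2 benzyl (E)-3-(trimethylsilyloxy)but-2-enoate
Product: 4 (1Z)-1-(benzyloxy)-1,3-bis(trimethylsilyloxy)buta-1,3-diene, via lithium dienolate 3 (not isolated)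
Conditions: LiN(iPr)2 (1.1 equiv), THF, −78 °C; Me3SiCl (1.2 equiv), −78 °C to rt; hexane, filter, concentrate; used crude
Reagents that add atoms: chlorotrimethylsilane, C[Si](C)(C)Cl
Why: Kinetic gamma-deprotonation of the silyloxy crotonate gives an extended ester enolate that is trapped on oxygen (silyl ketene acetal formation), the standard second silylation.

**Step 3**
Reactants: 5 ethyl 3-oxooctanoate; 6 ethylene glycol
Product: 7 ethyl 2-(2-pentyl-1,3-dioxolan-2-yl)acetate
Conditions: p-TsOH (cat.), toluene, reflux, Dean–Stark
Reagents that add atoms: none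
Why: Acid-catalysed ketalization with azeotropic removal of water is routine for beta-keto esters, since only the ketone carbonyl reacts.

**Step 4**
Reactants: 7 ethyl 2-(2-pentyl-1,3-dioxolan-2-yl)acetate
Product: 8 potassium 2-(2-pentyl-1,3-dioxolan-2-yl)acetate
Conditions: KOH (1.0 equiv), EtOH/H2O, rt; evaporate, dry by toluene azeotrope
Reagents that add atoms: potassium hydroxide, [K+].[OH-]
Why: Saponification leaves the base-stable dioxolane untouched, and isolating the dry salt avoids acidifying a beta-ketal acid.

**Step 5**
Reactants: 8 potassium 2-(2-pentyl-1,3-dioxolan-2-yl)acetate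
Product: 9 2-(2-pentyl-1,3-dioxolan-2-yl)acetyl chloride
Conditions: (COCl)2 (1.5 equiv), CH2Cl2, 0 °C to rt; filter, concentrate; used at once
Reagents that add atoms: oxalyl chloride, O=C(Cl)C(=O)Cl
Why: A carboxylate salt forms the acid chloride with oxalyl chloride through a mixed anhydride that loses CO and CO2, and because KCl rather than HCl is the by-product the acid-labile ketal stays closed.

**Step 6 (key step)**
Reactants: 4 (1Z)-1-(benzyloxy)-1,3-bis(trimethylsilyloxy)buta-1,3-diene; 9 2-(2-pentyl-1,3-dioxolan-2-yl)acetyl chloride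
Product: 12 benzyl 2,4-dihydroxy-6-pentylbenzoate, via open-chain 3,5-dioxo ester ketal 10 (not isolated), via cyclised hydroxyethoxy dione 11 (not isolated)
Conditions: 4 (1.3 equiv) and 9 premixed in CH2Cl2, −78 °C; TiCl4 (2 equiv) dropwise, −78 °C to 0 °C; then H2O
Reagents that add atoms: none
Why: This is the known TiCl4-mediated formal (3+3) cyclocondensation of 1,3-bis(silyloxy)dienes with ketal-masked beta-keto acid chlorides: the terminal CH2 of 4, its most nucleophilic vinylogous site, is acylated by 9 at −78 °C with loss of a silyl group and forms the C3–C4 bond of ring B (10). TiCl4 then opens the dioxolane to an oxocarbenium ion, and the titanium-bound enol carbon between ester and ketone attacks it in a Mukaiyama aldol-type 6-exo-trig closure that forms the C1–C6 bond (11). Beta-elimination of the 2-hydroxyethoxy group and enolization of both ketones give the arene, so aromatization drives the sequence. The two transient stereocentres of 11 vanish and 12 contains none. The selectivity needed is regiochemical (2,4-dihydroxy-6-pentyl rather than 2,6-dihydroxy-4-pentyl), and it is secured because the acyl chloride is far more electrophilic than the un-ionized ketal at −78 °C and because 4 and 9 are mixed before the Lewis acid is added, after which only one six-membered closure is possible. The benzyl ester should tolerate TiCl4 as long as the mixture stays at or below 0 °C.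

**Step 7**
Reactants: 13 methyl 2,4-dihydroxy-6-methylbenzoate (methyl orsellinate)
Product: 14 methyl 2-hydroxy-4-methoxy-6-methylbenzoate
Conditions: MeI (1.1 equiv), K2CO3 (1.1 equiv), acetone, reflux
Reagents that add atoms: iodomethane, CI
Why: In this Williamson etherification with one equivalent of reagents only the free 4-hydroxyl reacts, because the 2-hydroxyl is held in a hydrogen bond to the ester carbonyl.

**Step 8**
Reactants: 14 methyl 2-hydroxy-4-methoxy-6-methylbenzoate
Product: 15 methyl 2-(benzyloxy)-4-methoxy-6-methylbenzoate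
Conditions: BnBr (1.3 equiv), K2CO3 (2 equiv), DMF, 60 °C
Reagents that add atoms: benzyl bromide, BrCc1ccccc1
Why: Williamson etherification in a polar solvent with heating and excess reagent overcomes the chelation of the remaining hydroxyl.

**Step 9**
Reactants: 16 hexanoyl chloride
Product: 17 N-methoxy-N-methylhexanamide
Conditions: MeNH(OMe)·HCl (1.1 equiv), Et3N (2.2 equiv), CH2Cl2, 0 °C to rt
Reagents that add atoms: N,O-dimethylhydroxylamine hydrochloride, CNOC.Cl
Why: N-acylation of the hydroxylamine by an acid chloride is the standard preparation of a Weinreb amide.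

**Step 10**
Reactants: 15 methyl 2-(benzyloxy)-4-methoxy-6-methylbenzoate; 17 N-methoxy-N-methylhexanamide
Product: 19 methyl 2-(benzyloxy)-4-methoxy-6-(2-oxoheptyl)benzoate, via benzylic lithium species 18 (not isolated)
Conditions: LiN(iPr)2 (2.2 equiv), THF, −78 °C; 17 (1.2 equiv), −78 to −40 °C; AcOH/THF quench at −78 °C
Reagents that add atoms: none
Why: Lateral lithiation of the ortho-toluate gives an ester-stabilized benzylic anion that undergoes a Weinreb ketone synthesis, in which the chelated tetrahedral adduct blocks over-addition and the di-ortho-substituted ester resists self-condensation.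

**Step 11**
Reactants: 19 methyl 2-(benzyloxy)-4-methoxy-6-(2-oxoheptyl)benzoate
Product: 20 methyl 2-(benzyloxy)-4-methoxy-6-[(2-pentyl-1,3-dioxolan-2-yl)methyl]benzoate
Conditions: Me3SiOCH2CH2OSiMe3 (2 equiv), Me3SiOTf (10 mol %), CH2Cl2, −78 to −20 °C; pyridine quench
Reagents that add atoms: 1,2-bis(trimethylsilyloxy)ethane, C[Si](C)(C)OCCO[Si](C)(C)C
Why: The aprotic low-temperature Noyori ketalization is driven by formation of hexamethyldisiloxane and avoids the hot protic acid that would favour enol lactonization onto the neighbouring ester.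

**Step 12**
Reactants: 20 methyl 2-(benzyloxy)-4-methoxy-6-[(2-pentyl-1,3-dioxolan-2-yl)methyl]benzoate
Product: 22 2-(benzyloxy)-4-methoxy-6-[(2-pentyl-1,3-dioxolan-2-yl)methyl]benzoic acid, via potassium carboxylate 21 (not isolated)
Conditions: KOH (5 equiv), DMSO/H2O, 90 °C; cold aq KHSO4 to pH 3–4, 0 °C, immediate extraction into EtOAc
Reagents that add atoms: potassium hydroxide, [K+].[OH-]
Why: Saponification of a di-ortho-substituted methyl benzoate needs hot KOH in aqueous DMSO, which benzyl ether and dioxolane withstand, and a brief cold acidification frees the acid without opening the ketal.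

**Step 13**
Reactants: 22 2-(benzyloxy)-4-methoxy-6-[(2-pentyl-1,3-dioxolan-2-yl)methyl]benzoic acid; 12 benzyl 2,4-dihydroxy-6-pentylbenzoate
Product: 23 benzyl 4-({2-(benzyloxy)-4-methoxy-6-[(2-pentyl-1,3-dioxolan-2-yl)methyl]benzoyl}oxy)-2-hydroxy-6-pentylbenzoate
Conditions: DCC (1.2 equiv), DMAP (0.2 equiv), CH2Cl2, 0 °C to rt
Reagents that add atoms: none
Why: The Steglich esterification is neutral enough for the ketal and acylates only the free 4-hydroxyl of 12, because the 2-hydroxyl is deactivated by its hydrogen bond to the benzyl ester carbonyl.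

**Step 14**
Reactants: 23 the 2-hydroxy depside of step 13
Product: 24 benzyl 4-({2-(benzyloxy)-4-methoxy-6-[(2-pentyl-1,3-dioxolan-2-yl)methyl]benzoyl}oxy)-2-methoxy-6-pentylbenzoate
Conditions: MeI (5 equiv), anhydrous K2CO3 (3 equiv), dry acetone, reflux
Reagents that add atoms: iodomethane, CI
Why: Williamson etherification of the only remaining hydroxyl should proceed cleanly, since anhydrous carbonate in acetone spares a depside ester whose carbonyl is shielded by two ortho substituents.

**Step 15**
Reactants: 24 the fully protected depside of step 14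
Product: 25 benzyl 4-{[2-(benzyloxy)-4-methoxy-6-(2-oxoheptyl)benzoyl]oxy}-2-methoxy-6-pentylbenzoate
Conditions: PPTS (0.3 equiv), acetone/H2O, 50 °C
Reagents that add atoms: water, O
Why: Acid-catalysed ketal hydrolysis with the weak acid PPTS in wet acetone cleaves the dialkyl dioxolane and should be too mild to hydrolyse the esters or to drive enol attack on the aryl ester.

**Step 16**
Reactants: 25 benzyl 4-{[2-(benzyloxy)-4-methoxy-6-(2-oxoheptyl)benzoyl]oxy}-2-methoxy-6-pentylbenzoate
Product: 26 confluentic acid
Conditions: H2 (1 atm), 10 % Pd on carbon, EtOAc, rt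
Reagents that add atoms: none
Why: Catalytic hydrogenolysis removes the benzyl ether and the benzyl ester together under neutral conditions that leave the aliphatic ketone, the aryl ester and the methyl ethers intact.

**Compound list**
1 | benzyl acetoacetate | CC(=O)CC(=O)OCc1ccccc1 | starting material
2 | benzyl (E)-3-(trimethylsilyloxy)but-2-enoate | C/C(O[Si](C)(C)C)=C\C(=O)OCc1ccccc1 | intermediate
3 | lithium 1-(benzyloxy)-3-(trimethylsilyloxy)buta-1,3-dien-1-olate, formed in the flask | C=C(O[Si](C)(C)C)/C=C(/OCc1ccccc1)[O-].[Li+] | intermediate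
4 | (1Z)-1-(benzyloxy)-1,3-bis(trimethylsilyloxy)buta-1,3-diene | C=C(O[Si](C)(C)C)/C=C(/OCc1ccccc1)O[Si](C)(C)C | intermediate
5 | ethyl 3-oxooctanoate | CCCCCC(=O)CC(=O)OCC | starting material
6 | ethylene glycol | OCCO | starting material
7 | ethyl 2-(2-pentyl-1,3-dioxolan-2-yl)acetate | CCCCCC1(CC(=O)OCC)OCCO1 | intermediate
8 | potassium 2-(2-pentyl-1,3-dioxolan-2-yl)acetate | CCCCCC1(CC(=O)[O-])OCCO1.[K+] | intermediate
9 | 2-(2-pentyl-1,3-dioxolan-2-yl)acetyl chloride | CCCCCC1(CC(=O)Cl)OCCO1 | intermediate
10 | benzyl 3,5-dioxo-6-(2-pentyl-1,3-dioxolan-2-yl)hexanoate, formed in the flask, written in its neutral keto form | CCCCCC1(CC(=O)CC(=O)CC(=O)OCc2ccccc2)OCCO1 | intermediate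
11 | benzyl 2-(2-hydroxyethoxy)-4,6-dioxo-2-pentylcyclohexane-1-carboxylate, formed in the flask as a mixture of diastereomers whose stereocentres are lost on aromatization | CCCCCC1(OCCO)CC(=O)CC(=O)C1C(=O)OCc1ccccc1 | intermediate
12 | benzyl 2,4-dihydroxy-6-pentylbenzoate | CCCCCc1cc(O)cc(O)c1C(=O)OCc1ccccc1 | intermediate
13 | methyl 2,4-dihydroxy-6-methylbenzoate (methyl orsellinate) | COC(=O)c1c(C)cc(O)cc1O | starting material
14 | methyl 2-hydroxy-4-methoxy-6-methylbenzoate | COC(=O)c1c(C)cc(OC)cc1O | intermediate
15 | methyl 2-(benzyloxy)-4-methoxy-6-methylbenzoate | COC(=O)c1c(C)cc(OC)cc1OCc1ccccc1 | intermediate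
16 | hexanoyl chloride | CCCCCC(=O)Cl | starting material
17 | N-methoxy-N-methylhexanamide | CCCCCC(=O)N(C)OC | intermediate
18 | benzylic lithium derivative of 15, formed in the flask | [Li+].[CH2-]c1cc(OC)cc(OCc2ccccc2)c1C(=O)OC | intermediate
19 | methyl 2-(benzyloxy)-4-methoxy-6-(2-oxoheptyl)benzoate | CCCCCC(=O)Cc1cc(OC)cc(OCc2ccccc2)c1C(=O)OC | intermediate
20 | methyl 2-(benzyloxy)-4-methoxy-6-[(2-pentyl-1,3-dioxolan-2-yl)methyl]benzoate | CCCCCC1(Cc2cc(OC)cc(OCc3ccccc3)c2C(=O)OC)OCCO1 | intermediate
21 | potassium 2-(benzyloxy)-4-methoxy-6-[(2-pentyl-1,3-dioxolan-2-yl)methyl]benzoate, formed in the flask | CCCCCC1(Cc2cc(OC)cc(OCc3ccccc3)c2C(=O)[O-])OCCO1.[K+] | intermediate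
22 | 2-(benzyloxy)-4-methoxy-6-[(2-pentyl-1,3-dioxolan-2-yl)methyl]benzoic acid | CCCCCC1(Cc2cc(OC)cc(OCc3ccccc3)c2C(=O)O)OCCO1 | intermediate
23 | benzyl 4-({2-(benzyloxy)-4-methoxy-6-[(2-pentyl-1,3-dioxolan-2-yl)methyl]benzoyl}oxy)-2-hydroxy-6-pentylbenzoate | CCCCCC1(Cc2cc(OC)cc(OCc3ccccc3)c2C(=O)Oc2cc(O)c(C(=O)OCc3ccccc3)c(CCCCC)c2)OCCO1 | intermediate
24 | benzyl 4-({2-(benzyloxy)-4-methoxy-6-[(2-pentyl-1,3-dioxolan-2-yl)methyl]benzoyl}oxy)-2-methoxy-6-pentylbenzoate | CCCCCC1(Cc2cc(OC)cc(OCc3ccccc3)c2C(=O)Oc2cc(OC)c(C(=O)OCc3ccccc3)c(CCCCC)c2)OCCO1 | intermediate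
25 | benzyl 4-{[2-(benzyloxy)-4-methoxy-6-(2-oxoheptyl)benzoyl]oxy}-2-methoxy-6-pentylbenzoate | CCCCCC(=O)Cc1cc(OC)cc(OCc2ccccc2)c1C(=O)Oc1cc(OC)c(C(=O)OCc2ccccc2)c(CCCCC)c1 | intermediate
26 | confluentic acid, 4-{[2-hydroxy-4-methoxy-6-(2-oxoheptyl)benzoyl]oxy}-2-methoxy-6-pentylbenzoic acid | CCCCCC(=O)Cc1cc(OC)cc(O)c1C(=O)Oc1cc(CCCCC)c(C(=O)O)c(OC)c1 | target

**Step count**
Total: 16 steps. Longest linear sequence: 9 steps (7, 8, 10, 11, 12, 13, 14, 15, 16). The ring B branch reaches the target in 8 steps (3, 4, 5, 6, 13–16).

**Steps most likely to fail**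

Step 6. TiCl4 may ionize the dioxolane or degrade the moisture-sensitive diene before acylation is complete. The benzyl ester may also be cleaved if the mixture warms, so conversion into the arene could stay low. The fallback sets out from 1 and 7 and comes back at 12. It makes the same two ring bonds one after the other by anionic chemistry. Compound 1 is converted into its dianion with LiN(iPr)2 (2.2 equiv, THF, −78 to 0 °C) and acylated at the terminal carbon by ester 7. This is a known acylation of beta-keto ester dianions with ketal-protected esters, and it gives 10 as an isolated compound. Dilute HCl in THF then removes the dioxolane to give benzyl 3,5,7-trioxododecanoate F1. A biomimetic polyketide aldol cyclization (Cs2CO3 or pH 9 buffer, then acid for the dehydration) joins C2 to C7 and delivers 12.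

Step 13. Acyl transfer from the carbodiimide adduct to the phenol may be slow at the di-ortho-substituted carbonyl. In that case rearrangement of the activated acid to an unreactive urea derivative, or participation of a ketal oxygen, could take over. The fallback sets out from 22 and comes back at 23. It replaces activation in the flask by an isolated, sterically small acyl halide and an anionic nucleophile. Acid 22 is treated with cyanuric fluoride and pyridine (CH2Cl2, −10 °C to rt) to give 2-(benzyloxy)-4-methoxy-6-[(2-pentyl-1,3-dioxolan-2-yl)methyl]benzoyl fluoride F2. Phenol 12 is deprotonated at its more acidic, unchelated 4-hydroxyl with NaH (1.0 equiv, THF, 0 °C), and this phenoxide is acylated by the acyl fluoride to give 23.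

Step 14. The chelated hydroxyl may be alkylated so slowly that carbonate-induced cleavage or intermolecular acyl transfer of the depside ester competes. The fallback sets out from 12 and comes back at 24. It methylates ring B before the depside bond exists.
- Selective allylation of the free 4-hydroxyl (allyl bromide 1.05 equiv, K2CO3, acetone) gives benzyl 4-(allyloxy)-2-hydroxy-6-pentylbenzoate F3.
- MeI and K2CO3 in DMF give benzyl 4-(allyloxy)-2-methoxy-6-pentylbenzoate F4.
- Tsuji–Trost deallylation (Pd(PPh3)4 cat., morpholine, THF) gives benzyl 4-hydroxy-2-methoxy-6-pentylbenzoate F5.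
- Steglich esterification of F5 with 22 (DCC, DMAP, CH2Cl2) gives 24 directly, bypassing 23.

**Further compounds**
F1 | step 6 | benzyl 3,5,7-trioxododecanoate | CCCCCC(=O)CC(=O)CC(=O)CC(=O)OCc1ccccc1
F2 | step 13 | 2-(benzyloxy)-4-methoxy-6-[(2-pentyl-1,3-dioxolan-2-yl)methyl]benzoyl fluoride | CCCCCC1(Cc2cc(OC)cc(OCc3ccccc3)c2C(=O)F)OCCO1
F3 | step 14 | benzyl 4-(allyloxy)-2-hydroxy-6-pentylbenzoate | CCCCCc1cc(OCC=C)cc(O)c1C(=O)OCc1ccccc1
F4 | step 14 | benzyl 4-(allyloxy)-2-methoxy-6-pentylbenzoate | CCCCCc1cc(OCC=C)cc(OC)c1C(=O)OCc1ccccc1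
F5 | step 14 | benzyl 4-hydroxy-2-methoxy-6-pentylbenzoate | CCCCCc1cc(O)cc(OC)c1C(=O)OCc1ccccc1
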